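Ring A is numbered C1 (prenyl), C2 (carries the ring-B oxygen), C3 (quaternary, prenyl), C4 (C=O), C5 (isobutyryl), C6 (enol OH); ring B is C2–O7–C8–C9–C3, with the CMe2OH group on C8.
Cuts: first the two C–CH3 bonds of the carbinol (back to acetyl, then to vinyl on C8), then C3–C9 and O7–C8 in one operation, which opens ring B and returns aromatic deoxycohumulone and a four-carbon bis-electrophile, then the ring–prenyl and ring–acyl bonds back to phloroglucinol.
Enabling feature: ring B is only a two-carbon bridge (C9, C8) between a prenylated ring carbon (C3) and the neighbouring oxygen (O7) of a phloroglucinol whose two prenylated carbons are mirror-related, so a but-2-ene-1,4-diyl bis-carbonate can deliver C9, C8 and a vinyl handle by C-allylation followed by O-allylation.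
Forward order: ring A is bought as phloroglucinol, acylated and C-prenylated twice; ring B is closed by the palladium-catalysed dearomative annulation; the vinyl group is oxidised to the methyl ketone and methylated to the carbinol.
Stereochemistry: C3 (S) and C8 (S, trans to the C3 prenyl) are both created in the annulation under a chiral diphosphine on palladium; later steps form no stereocenter and are run so that C8 does not enolise.

Key step: step 4

Assumption: the sense of induction of the Trost ligand on this nucleophile cannot be derived with certainty, so the route is written for the ligand enantiomer that delivers 9, to be identified in a first run.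
Remark: the dearomatised triketones are written as one enol tautomer of a rapidly equilibrating set; in the systematic names C3 is C3a and C8 is C2 of the 3,3a-dihydrobenzofuran-4(2H)-one core.

Step 1
Reactants: 1 phloroglucinol; 2 isobutyryl chloride
Product: 3 2,4,6-trihydroxyisobutyrophenone (2-methyl-1-(2,4,6-trihydroxyphenyl)propan-1-one)
Conditions: AlCl3 (3 equiv), PhNO2, 65 °C; then ice/aq HCl
Reagents that add atoms: none
Why: Friedel–Crafts acylation of the very electron-rich phloroglucinol should stop after one acyl group because the new ketone, complexed to AlCl3 and hydrogen-bonded to both ortho hydroxyls, deactivates the ring.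

Step 2
Reactants: 3 2,4,6-trihydroxyisobutyrophenone; 4 prenyl bromide (2.1 equiv)
Product: 5 deoxycohumulone (1-[2,4,6-trihydroxy-3,5-bis(3-methylbut-2-en-1-yl)phenyl]-2-methylpropan-1-one)
Conditions: 10% aq KOH, 0 °C; then aq HCl
Reagents that add atoms: none
Why: Base-mediated C-alkylation of the ambident phloroglucinolate in water goes to carbon because the oxygens are hydrogen-bonded, and since the two free ring positions are equivalent, two equivalents of the allylic bromide should give the symmetric 3,5-diprenyl compound.

Step 3
Reactants: 6 cis-but-2-ene-1,4-diol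
Product: 7 (Z)-but-2-ene-1,4-diyl bis(methyl carbonate)
Conditions: ClCO2Me (2.5 equiv), pyridine, CH2Cl2, 0 °C → rt
Reagents that add atoms: methyl chloroformate, COC(Cl)=O
Why: O-Acylation of both primary allylic hydroxyls with a chloroformate (carbonate formation) leaves the Z alkene untouched and installs leaving groups that zerovalent palladium ionises without added base.

Step 4
Reactants: 5 deoxycohumulone; 7 (Z)-but-2-ene-1,4-diyl bis(methyl carbonate) (1.05 equiv)
Product: 9 (2S,3aS)-6-hydroxy-5-isobutyryl-3a,7-bis(3-methylbut-2-en-1-yl)-2-vinyl-3,3a-dihydrobenzofuran-4(2H)-one, via C-allylated allylic carbonate 8 (not isolated)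
Conditions: Pd2(dba)3·CHCl3 (2.5 mol %), DACH-phenyl Trost ligand (7.5 mol %, used as whichever enantiomer delivers the 2S,3aS product), THF (0.05 M), 0 °C → rt
Reagents that add atoms: none
Why: Proposed new method: zerovalent palladium ionises one carbonate of 7 and 5, deprotonated by the methoxide this sets free, attacks the π-allyl complex through one of its prenyl-bearing ring carbons, which dearomatises ring A and forms bond C3–C9 of 8 (E alkene after syn/anti equilibration of the allyl unit). Ionisation of the second carbonate and attack of the enol oxygen on the internal allyl terminus then closes ring B in the 5-exo mode (bond O7–C8) and leaves the vinyl group on C8. The closest known reaction types are the palladium-catalysed tandem C-allylation/O-allylation of cyclic 1,3-diketones with but-2-ene-1,4-diyl bis-carbonates to 2-vinyl-2,3-dihydrofurans and the palladium-catalysed dearomative allylation of acylphloroglucinols, and what is new is their enantioselective union on a phloroglucinol. C3 is set by the chiral pocket of the ligand, which must tell apart the two mirror-related faces of either prenylated carbon of the symmetric nucleophile, and C8 is set in the ring closure, where the two faces of the monosubstituted allyl unit interconvert by η3–η1–η3 slippage at its CH2 end so that ligand and C3 together can select the isomer with vinyl trans to the C3 prenyl group. The step needs closure through the oxygen on C2 and not the one on C4 and needs the trans isomer, and both are backed by thermodynamics because the product is an allyl vinylogous ester that zerovalent palladium re-ionises: closure at the C2 oxygen keeps the hydrogen-bonded acyl-diketone chelate of C4, C5 and C6 intact and the trans isomer avoids the 1,3-contact of vinyl and prenyl across ring B. Aryl allyl ethers from O-allylation are likewise re-ionised and funnel to the C-allylated dienone, closure through carbon would give a strained bridged ring, and oligomerisation is held down by dilution and by keeping 7 close to one equivalent.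

Step 5
Reactants: 9 (2S,3aS)-6-hydroxy-5-isobutyryl-3a,7-bis(3-methylbut-2-en-1-yl)-2-vinyl-3,3a-dihydrobenzofuran-4(2H)-one
Product: 10 (2S,3aS)-2-acetyl-6-hydroxy-5-isobutyryl-3a,7-bis(3-methylbut-2-en-1-yl)-3,3a-dihydrobenzofuran-4(2H)-one
Conditions: PdCl2 (10 mol %), Cu(OAc)2 (20 mol %), O2 (1 atm), DMA/H2O (7:1), rt
Reagents that add atoms: water, O
Why: In this Tsuji–Wacker oxidation divalent palladium should hydroxypalladate the monosubstituted vinyl group in the Markovnikov sense far faster than the trisubstituted prenyl alkenes, the vinylogous-ester oxygen O7 being too poor a donor to steer water to the terminal carbon, while the chloride-poor, near-neutral medium keeps C8, now α to a ketone, from epimerising; no stereocenter is formed.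

Step 6
Reactants: 10 (2S,3aS)-2-acetyl-6-hydroxy-5-isobutyryl-3a,7-bis(3-methylbut-2-en-1-yl)-3,3a-dihydrobenzofuran-4(2H)-one
Product: 12 (2S,3aS)-6-hydroxy-2-(2-hydroxypropan-2-yl)-5-isobutyryl-3a,7-bis(3-methylbut-2-en-1-yl)-3,3a-dihydrobenzofuran-4(2H)-one (CNP0361579.1), via bromomagnesium triketonate 11 (not isolated)
Conditions: MeMgBr (3.5 equiv), THF, −78 → −20 °C; then aq NH4Cl
Reagents that add atoms: methylmagnesium bromide, C[Mg]Br
Why: In this Grignard addition the first equivalent of MeMgBr deprotonates the acidic enol to the triketonate 11, whose delocalised charge shields the ring carbonyl, the isobutyryl group and the vinylogous ester, so the remaining reagent should add only to the methyl ketone, which is activated by chelation to O7 and reacts at low temperature faster than it enolises; the new carbinol carbon carries two methyl groups and is no stereocenter.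

Compound list
1 | phloroglucinol | Oc1cc(O)cc(O)c1 | starting material
2 | isobutyryl chloride | CC(C)C(Cl)=O | starting material
3 | 2,4,6-trihydroxyisobutyrophenone | CC(C)C(=O)c1c(O)cc(O)cc1O | intermediate
4 | prenyl bromide (1-bromo-3-methylbut-2-ene) | CC(C)=CCBr | starting material
5 | deoxycohumulone (2,4,6-trihydroxy-3,5-diprenylisobutyrophenone) | CC(C)=CCc1c(O)c(CC=C(C)C)c(O)c(C(=O)C(C)C)c1O | intermediate
6 | cis-but-2-ene-1,4-diol | OC/C=C\CO | starting material
7 | (Z)-but-2-ene-1,4-diyl bis(methyl carbonate) | COC(=O)OC/C=C\COC(=O)OC | intermediate
8 | (6R)-3,5-dihydroxy-2-isobutyryl-6-[(E)-4-(methoxycarbonyloxy)but-2-en-1-yl]-4,6-bis(3-methylbut-2-en-1-yl)cyclohexa-2,4-dien-1-one (formed in the flask in step 4; same spatial arrangement at the quaternary carbon as C3 of 9) | CC(C)=CCC1=C(O)[C@](CC=C(C)C)(C/C=C/COC(=O)OC)C(=O)C(C(=O)C(C)C)=C1O | intermediate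
9 | (2S,3aS)-6-hydroxy-5-isobutyryl-3a,7-bis(3-methylbut-2-en-1-yl)-2-vinyl-3,3a-dihydrobenzofuran-4(2H)-one (vinyl trans to the 3a-prenyl group) | CC(C)=CCC1=C2O[C@H](C=C)C[C@]2(CC=C(C)C)C(=O)C(C(=O)C(C)C)=C1O | intermediate
10 | (2S,3aS)-2-acetyl-6-hydroxy-5-isobutyryl-3a,7-bis(3-methylbut-2-en-1-yl)-3,3a-dihydrobenzofuran-4(2H)-one | CC(C)=CCC1=C2O[C@H](C(C)=O)C[C@]2(CC=C(C)C)C(=O)C(C(=O)C(C)C)=C1O | intermediate
11 | bromomagnesium triketonate of 10 (formed in the flask in step 6) | CC(C)=CCC1=C2O[C@H](C(C)=O)C[C@]2(CC=C(C)C)C(=O)C(C(=O)C(C)C)=C1[O-].[Mg+2].[Br-] | intermediate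
12 | (2S,3aS)-6-hydroxy-2-(2-hydroxypropan-2-yl)-5-isobutyryl-3a,7-bis(3-methylbut-2-en-1-yl)-3,3a-dihydrobenzofuran-4(2H)-one (CNP0361579.1) | CC(C)=CCC1=C2O[C@H](C(C)(C)O)C[C@]2(CC=C(C)C)C(=O)C(C(=O)C(C)C)=C1O | target

Total step count: 6.
Longest linear sequence: 5 steps (steps 1, 2, 4, 5, 6, from phloroglucinol to 12); step 3 is a one-step side branch.

Steps most likely to fail

Step 4 (bears the label). What may go wrong: weak discrimination between the two mirror-related faces of either prenylated carbon, closure through the acyl-chelated oxygen, a poor trans/cis ratio at C8, or intermolecular capture of the second allyl complex leading to oligomers. The fallback sets out from 5 and uses known chemistry. Treatment with (E)-1,4-dibromobut-2-ene and K2CO3 in acetone at rt should give, by the base-mediated dearomative C-alkylation long used for lupulone-type triketones, the racemic allylic bromide 6-[(E)-4-bromobut-2-en-1-yl]-3,5-dihydroxy-2-isobutyryl-4,6-bis(3-methylbut-2-en-1-yl)cyclohexa-2,4-dien-1-one F1. Its enol oxygen on C2 should then close ring B by intramolecular SN2′ displacement of bromide, the established route from cyclic 1,3-diones and 1,4-dibromobut-2-ene to 2-vinyl-2,3-dihydrofurans. The expected product is the racemic trans vinyl dihydrofuran, that is 9 together with its mirror image (2R,3aR)-6-hydroxy-5-isobutyryl-3a,7-bis(3-methylbut-2-en-1-yl)-2-vinyl-3,3a-dihydrobenzofuran-4(2H)-one F2. Preparative HPLC on a chiral stationary phase should separate the two, and the route is rejoined at 9.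

Step 5. What may go wrong: oxypalladation of the neighbouring prenyl alkene by the C6 enol hydroxyl, aerobic oxidation of the electron-rich ring carbon C1, binding of the metals by the triketonate, or anti-Markovnikov attack giving the aldehyde. The fallback sets out from 9 and masks the enol before the oxidation. O-Methylation with TMSCHN2 (MeOH/toluene, 0 °C) should give the vinylogous methyl ester (2S,3aS)-5-isobutyryl-6-methoxy-3a,7-bis(3-methylbut-2-en-1-yl)-2-vinyl-3,3a-dihydrobenzofuran-4(2H)-one F3, which has no enol hydroxyl or enolate left to cyclise, be oxidised or bind the metal. The same Wacker oxidation should then give the methoxy methyl ketone (2S,3aS)-2-acetyl-5-isobutyryl-6-methoxy-3a,7-bis(3-methylbut-2-en-1-yl)-3,3a-dihydrobenzofuran-4(2H)-one F4. Nucleophilic demethylation with LiCl in DMF at 60 °C, the usual unmasking of such vinylogous esters, should return the route at 10; it is done before the Grignard step because only the free triketonate is inert to MeMgBr.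

Step 2. What may go wrong: alkylation running on to the dearomatised triprenyl compound, O-prenylation, and incomplete second alkylation, which together erode the supply of 5. The fallback sets out from 3 and changes from phenoxide alkylation to electrophilic aromatic substitution: 2-methylbut-3-en-2-ol and BF3·OEt2 in dioxane at rt (Friedel–Crafts prenylation of the neutral phenol by a prenyl cation equivalent) should avoid O-alkylation and dearomatising over-alkylation. It returns the route at 5 and passes through no compound outside the list (F0).

Further compounds
F1 | step 4 | racemic 6-[(E)-4-bromobut-2-en-1-yl]-3,5-dihydroxy-2-isobutyryl-4,6-bis(3-methylbut-2-en-1-yl)cyclohexa-2,4-dien-1-one | CC(C)=CCC1=C(O)C(CC=C(C)C)(C/C=C/CBr)C(=O)C(C(=O)C(C)C)=C1O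
F2 | step 4 | (2R,3aR)-6-hydroxy-5-isobutyryl-3a,7-bis(3-methylbut-2-en-1-yl)-2-vinyl-3,3a-dihydrobenzofuran-4(2H)-one | CC(C)=CCC1=C2O[C@@H](C=C)C[C@@]2(CC=C(C)C)C(=O)C(C(=O)C(C)C)=C1O
F3 | step 5 | (2S,3aS)-5-isobutyryl-6-methoxy-3a,7-bis(3-methylbut-2-en-1-yl)-2-vinyl-3,3a-dihydrobenzofuran-4(2H)-one | CC(C)=CCC1=C2O[C@H](C=C)C[C@]2(CC=C(C)C)C(=O)C(C(=O)C(C)C)=C1OC
F4 | step 5 | (2S,3aS)-2-acetyl-5-isobutyryl-6-methoxy-3a,7-bis(3-methylbut-2-en-1-yl)-3,3a-dihydrobenzofuran-4(2H)-one | CC(C)=CCC1=C2O[C@H](C(C)=O)C[C@]2(CC=C(C)C)C(=O)C(C(=O)C(C)C)=C1OC
F0 | step 2 | none | none
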